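What was left of the two substrates after 4.00 min in the north-east run, 40.5 % right-handed substrate against 39.0 % left-handed substrate, was the last of that run's readings, and I chose it as the basis for deciding how long to leave the next flask.

common to all: left-handed substrate 0.052 M; right-handed substrate 0.052 M
- north-east: partner 6 equiv; run made earlier
- Thursday's: partner 3.00 equiv; time 12 min
- Monday's: partner 3.00 equiv; time 40 min

north-east run (percent of the left-handed substrate and right-handed substrate together charged)

| time / min | right-handed substrate / % | left-handed substrate / % |
|---|---|---|
| 0.250 | 49.9 | 48.7 |
| 0.500 | 48.5 | 49.3 |
| 0.833 | 48.3 | 46.5 |
| 1.33 | 46.6 | 45.6 |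
| 2.00 | 44.1 | 42.3 |
| 4.00 | 40.5 | 39.0 |

(each reading ± 0.5 percentage points)

- partner is single-handed; left-handed substrate and right-handed substrate are mirror images of each other, charged as a racemate, each of them at the stated concentration
- the numbers in the tables scatter by 0.5 percentage points (one standard deviation)
- candidate steps: 2 partner -> homo dimer; right-handed substrate <-> achiral form; partner + left-handed substrate -> left-handed product; partner + right-handed substrate -> right-handed product; left-handed substrate <-> achiral form
- an excess is the difference of the two amounts in percent of their sum
- an excess is below zero if the other one leads
- the handed part of partner does not stay in what it makes, so the products of the two hands are mirror images too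

* which of the two ends with the higher excess of right-handed substrate over left-handed substrate among what is left of the two ("neither" if they lie within 2 percentage points) (Thursday's / Monday's / neither)
* excess of right-handed substrate over left-handed substrate among what is left of the two at the end, Thursday's
* excess of right-handed substrate over left-handed substrate among what is left of the two at the end, Monday's

I called the excess of right-handed substrate over left-handed substrate e; in that leftover it was 1.89 %. Partner was charged at 6 equiv, more than either substrate, so I treated each hand's loss to partner as pseudo-first-order, with a rate proportional to [partner]. I therefore took e to grow with [partner] × t, and defined the handedness yield g, the excess gained per unit of [partner] × t, as 0.0151 M⁻¹ min⁻¹. This is a rough figure, since each reading scatters by 0.5 percentage points and the excess at 2.00 min was already 2.08 %.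

With the same charge of 0.156 M partner and that concentration held:

e(Thursday's, 12 min) = g × [partner] × t = 2.83 %

e(Monday's, 40 min) = g × [partner] × t = 9.43 %

That gap is wider than the margin of 2 points, so my reckoning said to leave the flask for the longer time.

The forecast named Monday's, at 3.2 % and 5.8 %, “less if racemisation acts”.

The flask gave 3.44 % on Thursday's and 4.10 % on Monday's, so the answer is neither: the gap of 0.66 points is smaller than the margin.

    2 partner → homo dimer (k = 0.200 M⁻¹ min⁻¹)
    right-handed substrate ⇌ achiral form (K = 1.50, k = 0.0360 min⁻¹)
    partner + left-handed substrate → left-handed product (k = 0.140 M⁻¹ min⁻¹)
    partner + right-handed substrate → right-handed product (k = 0.0840 M⁻¹ min⁻¹)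
    left-handed substrate ⇌ achiral form (K = 1.50, k = 0.0360 min⁻¹)

My 9.43 % for Monday's stood far above the flask's 4.10 %, while my 2.83 % for Thursday's lay nearer its 3.44 %. In Monday's flask, right-handed substrate went to achiral form (forward step alone) 2.7 times faster than to right-handed product at the start and 11 times faster at 40.0 min, when 24 % of the partner remained. For the same flask left until 15 min, g × [partner] × t gives 3.53 %; the computed excess there is 3.86 %.

Readings and results are simulated for an exercise, and the scatter is random.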